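Ring A (benzoic acid numbering: C1 CO2H, C2 OMe, C3 carbinol chain, C6 OAr) is cut at two adjacent bonds, the ether bond O–C6 and the bond from C1 to carboxyl carbon C7. A 3-methoxyaryne across C1 and C6 takes up the ring B phenoxide and CO2 in one operation, so hindered ether and crowded acid arise together. The step exploits the array C2(OMe)–C1–C6 of ring A: the C2 methoxy group sends the phenoxide to remote C6 and stabilises the anion at C1. The precursor is an o-silylaryl triflate carrying the (S)-configured, silyl-protected carbinol chain at C3; its partner is ring B as allyl ether and dioxane acetal.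

Key step: step 12

Remark: the target SMILES defines the carbinol centre as (S); 2-hydroxy-3-methoxy-5-methylbenzaldehyde is taken as a catalogue compound, which fixes the oxygenation pattern of ring B from the start.

**Ring A: aryne precursor**

Step 1
Reactants: 1 4-hydroxy-2-methoxybenzaldehyde
Product: 2 4-formyl-3-methoxyphenyl N,N-diethylcarbamate
Conditions: Et2NCOCl, K2CO3, MeCN, reflux
Reagents that add atoms: N,N-diethylcarbamoyl chloride, CCN(CC)C(Cl)=O
Why: O-carbamoylation of the potassium phenoxide by the carbamoyl chloride gives a group that protects the phenol through the next steps and later directs ortho-metalation.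

Step 2
Reactants: 2 4-formyl-3-methoxyphenyl N,N-diethylcarbamate; 3 isobutylmagnesium bromide
Product: 4 rac-4-(1-hydroxy-3-methylbutyl)-3-methoxyphenyl N,N-diethylcarbamate
Conditions: THF, −78 → 0 °C; aq. NH4Cl
Reagents that add atoms: none
Why: Grignard addition to the aldehyde, which is far more electrophilic than the aryl diethylcarbamate at low temperature; the carbinol centre forms as a racemate and is erased in step 3.

Step 3
Reactants: 4 rac-4-(1-hydroxy-3-methylbutyl)-3-methoxyphenyl N,N-diethylcarbamate
Product: 5 3-methoxy-4-(3-methylbutanoyl)phenyl N,N-diethylcarbamate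
Conditions: Dess–Martin periodinane, CH2Cl2, rt
Reagents that add atoms: none
Why: Dess–Martin oxidation of a secondary benzylic alcohol to the aryl ketone proceeds under neutral conditions that leave the carbamate untouched.

Step 4
Reactants: 5 3-methoxy-4-(3-methylbutanoyl)phenyl N,N-diethylcarbamate
Product: 6 4-[(S)-1-hydroxy-3-methylbutyl]-3-methoxyphenyl N,N-diethylcarbamate
Conditions: (R)-2-methyl-CBS-oxazaborolidine (20 mol%), BH3·SMe2, THF, −20 °C; MeOH
Reagents that add atoms: none
Why: Corey–Bakshi–Shibata reduction, in which the ketone binds to the oxazaborolidine–borane complex with the aryl group as the large substituent, so that the (R)-catalyst should deliver hydride to the face that gives the (S)-carbinol.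

Step 5
Reactants: 6 4-[(S)-1-hydroxy-3-methylbutyl]-3-methoxyphenyl N,N-diethylcarbamate
Product: 7 4-[(S)-1-(tert-butyldimethylsilyloxy)-3-methylbutyl]-3-methoxyphenyl N,N-diethylcarbamate
Conditions: TBSOTf, 2,6-lutidine, CH2Cl2, 0 °C
Reagents that add atoms: tert-butyldimethylsilyl trifluoromethanesulfonate, CC(C)(C)[Si](C)(C)OS(=O)(=O)C(F)(F)F
Why: O-silylation of the hindered secondary alcohol with a silyl triflate and a non-nucleophilic base gives a TBS ether that tolerates organolithium, hydride and the fluoride source of step 12.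

Step 6
Reactants: 7 4-[(S)-1-(tert-butyldimethylsilyloxy)-3-methylbutyl]-3-methoxyphenyl N,N-diethylcarbamate
Product: 9 4-[(S)-1-(tert-butyldimethylsilyloxy)-3-methylbutyl]-3-methoxy-2-(trimethylsilyl)phenyl N,N-diethylcarbamate, via aryllithium 8 (not isolated)
Conditions: s-BuLi, TMEDA, THF, −78 °C; TMSCl, −78 °C → rt
Reagents that add atoms: chlorotrimethylsilane, C[Si](C)(C)Cl
Why: Directed ortho-metalation, in which the carbamate and the methoxy group cooperate so that the proton between them is removed, and the aryllithium is silylated cold before an anionic Fries shift can set in.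

Step 7
Reactants: 9 4-[(S)-1-(tert-butyldimethylsilyloxy)-3-methylbutyl]-3-methoxy-2-(trimethylsilyl)phenyl N,N-diethylcarbamate
Product: 10 4-[(S)-1-(tert-butyldimethylsilyloxy)-3-methylbutyl]-3-methoxy-2-(trimethylsilyl)phenol
Conditions: LiAlH4, THF, 0 °C → rt; Na2SO4·10H2O
Reagents that add atoms: none
Why: Hydride reduction of the carbamate carbonyl expels the phenoxide (the carbamoyl group leaves as an amine) under non-acidic conditions that spare the aryl–silicon bond and the TBS ether.

Step 8
Reactants: 10 4-[(S)-1-(tert-butyldimethylsilyloxy)-3-methylbutyl]-3-methoxy-2-(trimethylsilyl)phenol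
Product: 11 4-[(S)-1-(tert-butyldimethylsilyloxy)-3-methylbutyl]-3-methoxy-2-(trimethylsilyl)phenyl trifluoromethanesulfonate
Conditions: Tf2O, pyridine, CH2Cl2, 0 °C
Reagents that add atoms: trifluoromethanesulfonic anhydride, O=S(=O)(OS(=O)(=O)C(F)(F)F)C(F)(F)F
Why: O-sulfonylation of the phenol with triflic anhydride and pyridine is the standard last step in the preparation of o-silylaryl triflates.

**Ring B: phenol partner**

Step 9
Reactants: 12 2-hydroxy-3-methoxy-5-methylbenzaldehyde
Product: 13 2,3-dihydroxy-5-methylbenzaldehyde
Conditions: BBr3, CH2Cl2, −78 °C → rt; H2O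
Reagents that add atoms: none
Why: Lewis acid cleavage of the aryl methyl ether, in which bromide attacks the methyl group of the boron-bound ether, is the usual way from an o-vanillin to a 2,3-dihydroxybenzaldehyde.

Step 10
Reactants: 13 2,3-dihydroxy-5-methylbenzaldehyde
Product: 15 3-(allyloxy)-2-hydroxy-5-methylbenzaldehyde, via disodium catecholate 14 (not isolated)
Conditions: NaH (2.2 equiv), DMSO, rt; allyl bromide (1.0 equiv); aq. HCl
Reagents that add atoms: allyl bromide, C=CCBr
Why: Williamson alkylation of the catechol dianion, in which the oxygen at C3 is not conjugated with the formyl group and is the more nucleophilic one, so that one equivalent of allyl bromide should alkylate O3 and leave O2 free.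

Step 11
Reactants: 15 3-(allyloxy)-2-hydroxy-5-methylbenzaldehyde
Product: 16 2-(allyloxy)-6-(1,3-dioxan-2-yl)-4-methylphenol
Conditions: 1,3-propanediol, p-TsOH (cat.), toluene, reflux, Dean–Stark
Reagents that add atoms: propane-1,3-diol, OCCCO
Why: Acid-catalysed acetalisation with azeotropic removal of water masks the aldehyde as a 1,3-dioxane that resists base, fluoride, the aryl anion of step 12 and zerovalent palladium.

**Coupling and endgame**

Step 12
Reactants: 11 4-[(S)-1-(tert-butyldimethylsilyloxy)-3-methylbutyl]-3-methoxy-2-(trimethylsilyl)phenyl trifluoromethanesulfonate; 16 2-(allyloxy)-6-(1,3-dioxan-2-yl)-4-methylphenol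
Product: 20 6-[2-(allyloxy)-6-(1,3-dioxan-2-yl)-4-methylphenoxy]-3-[(S)-1-(tert-butyldimethylsilyloxy)-3-methylbutyl]-2-methoxybenzoic acid, via potassium phenoxide 17 (not isolated), via aryne 18 (not isolated), via arylpotassium 19 (not isolated)
Conditions: 16, KH, 18-crown-6, THF, 0 °C; then CO2 (1 atm), 11, KF, 0 °C → rt; aq. HCl to pH 3–4, 0 °C
Reagents that add atoms: carbon dioxide, O=C=O
Why: Proposed new method: fluoride attacks the trimethylsilyl group of 11 and triflate leaves from the neighbouring carbon to give aryne 18; phenoxide 17 adds to the aryne carbon remote from the methoxy group (O–C6 bond) and the aryl anion 19 left at C1 attacks CO2 (C1–C7 bond), so the carboxylate forms in the same flask. The closest known reaction type is the fluoride-triggered three-component coupling of arynes with amines and CO2 to anthranilic acids, together with the established O-arylation of phenoxides by 3-methoxyarynes; here the intermediate is a free aryl anion and not a zwitterion, which is why the phenoxide is preformed with KH and the medium is THF without acidic O–H or N–H. No ring is closed and no stereocentre is created, and the (S)-silyl ether is a spectator. The step needs regioselectivity (oxygen at C6, carbon at C1), and the C2 methoxy group secures it by distorting the aryne toward attack at the remote carbon and by stabilising the negative charge at C1 inductively. It also needs carboxylation to outrun protonation, which the CO2 atmosphere, the aprotic medium and the acetal mask on the ring B aldehyde (no internal electrophile for the aryl anion) are chosen to ensure.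

Step 13
Reactants: 20 6-[2-(allyloxy)-6-(1,3-dioxan-2-yl)-4-methylphenoxy]-3-[(S)-1-(tert-butyldimethylsilyloxy)-3-methylbutyl]-2-methoxybenzoic acid
Product: 21 3-[(S)-1-(tert-butyldimethylsilyloxy)-3-methylbutyl]-6-[2-(1,3-dioxan-2-yl)-6-hydroxy-4-methylphenoxy]-2-methoxybenzoic acid
Conditions: Pd(PPh3)4 (5 mol%), morpholine, THF, rt
Reagents that add atoms: none
Why: Tsuji–Trost deallylation, in which zerovalent palladium ionises the allyl aryl ether to a π-allyl complex that morpholine intercepts, runs under neutral conditions that spare the silyl ether, the acetal and the acid.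

Step 14
Reactants: 21 3-[(S)-1-(tert-butyldimethylsilyloxy)-3-methylbutyl]-6-[2-(1,3-dioxan-2-yl)-6-hydroxy-4-methylphenoxy]-2-methoxybenzoic acid
Product: 23 tenellic acid B: 6-(2-formyl-6-hydroxy-4-methylphenoxy)-3-[(S)-1-hydroxy-3-methylbutyl]-2-methoxybenzoic acid, via carbinol acetal 22 (not isolated)
Conditions: TBAF, THF, rt; then 1 M aq. HCl, 0 °C → rt
Reagents that add atoms: water, O
Why: Fluoride cleaves the TBS ether through the strong Si–F bond and the acidification that follows hydrolyses the 1,3-dioxane to the aldehyde in the same flask, with the acid kept dilute and cold so that the (S)-benzylic carbinol does not ionise.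

**Compound list**

1 | 4-hydroxy-2-methoxybenzaldehyde | COc1cc(O)ccc1C=O | starting material
2 | 4-formyl-3-methoxyphenyl N,N-diethylcarbamate | CCN(CC)C(=O)Oc1ccc(C=O)c(OC)c1 | intermediate
3 | isobutylmagnesium bromide | CC(C)C[Mg]Br | starting material
4 | rac-4-(1-hydroxy-3-methylbutyl)-3-methoxyphenyl N,N-diethylcarbamate | CCN(CC)C(=O)Oc1ccc(C(O)CC(C)C)c(OC)c1 | intermediate
5 | 3-methoxy-4-(3-methylbutanoyl)phenyl N,N-diethylcarbamate | CCN(CC)C(=O)Oc1ccc(C(=O)CC(C)C)c(OC)c1 | intermediate
6 | 4-[(S)-1-hydroxy-3-methylbutyl]-3-methoxyphenyl N,N-diethylcarbamate | CCN(CC)C(=O)Oc1ccc([C@@H](O)CC(C)C)c(OC)c1 | intermediate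
7 | 4-[(S)-1-(tert-butyldimethylsilyloxy)-3-methylbutyl]-3-methoxyphenyl N,N-diethylcarbamate | CCN(CC)C(=O)Oc1ccc([C@@H](O[Si](C)(C)C(C)(C)C)CC(C)C)c(OC)c1 | intermediate
8 | 2-lithio derivative of 7 (lithium on the carbon between carbamate and methoxy group) | CCN(CC)C(=O)Oc1ccc([C@@H](O[Si](C)(C)C(C)(C)C)CC(C)C)c(OC)c1[Li] | intermediate
9 | 4-[(S)-1-(tert-butyldimethylsilyloxy)-3-methylbutyl]-3-methoxy-2-(trimethylsilyl)phenyl N,N-diethylcarbamate | CCN(CC)C(=O)Oc1ccc([C@@H](O[Si](C)(C)C(C)(C)C)CC(C)C)c(OC)c1[Si](C)(C)C | intermediate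
10 | 4-[(S)-1-(tert-butyldimethylsilyloxy)-3-methylbutyl]-3-methoxy-2-(trimethylsilyl)phenol | Oc1ccc([C@@H](O[Si](C)(C)C(C)(C)C)CC(C)C)c(OC)c1[Si](C)(C)C | intermediate
11 | 4-[(S)-1-(tert-butyldimethylsilyloxy)-3-methylbutyl]-3-methoxy-2-(trimethylsilyl)phenyl trifluoromethanesulfonate | COc1c([C@@H](O[Si](C)(C)C(C)(C)C)CC(C)C)ccc(OS(=O)(=O)C(F)(F)F)c1[Si](C)(C)C | intermediate
12 | 2-hydroxy-3-methoxy-5-methylbenzaldehyde | COc1cc(C)cc(C=O)c1O | starting material
13 | 2,3-dihydroxy-5-methylbenzaldehyde | Cc1cc(O)c(O)c(C=O)c1 | intermediate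
14 | disodium 3-formyl-5-methylbenzene-1,2-diolate | Cc1cc([O-])c([O-])c(C=O)c1.[Na+].[Na+] | intermediate
15 | 3-(allyloxy)-2-hydroxy-5-methylbenzaldehyde | C=CCOc1cc(C)cc(C=O)c1O | intermediate
16 | 2-(allyloxy)-6-(1,3-dioxan-2-yl)-4-methylphenol | Cc1cc(OCC=C)c(O)c(C2OCCCO2)c1 | intermediate
17 | potassium 2-(allyloxy)-6-(1,3-dioxan-2-yl)-4-methylphenoxide | Cc1cc(OCC=C)c([O-])c(C2OCCCO2)c1.[K+] | intermediate
18 | 3-methoxy-4-[(S)-1-(tert-butyldimethylsilyloxy)-3-methylbutyl]benzyne (triple bond between the former C–Si and C–OTf carbons) | COC1=C([C@@H](O[Si](C)(C)C(C)(C)C)CC(C)C)C=CC#C1 | intermediate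
19 | arylpotassium from addition of 17 to 18 (potassium at C1 of ring A, aryloxy group at C6) | COc1c([C@@H](O[Si](C)(C)C(C)(C)C)CC(C)C)ccc(Oc2c(OCC=C)cc(C)cc2C2OCCCO2)c1[K] | intermediate
20 | 6-[2-(allyloxy)-6-(1,3-dioxan-2-yl)-4-methylphenoxy]-3-[(S)-1-(tert-butyldimethylsilyloxy)-3-methylbutyl]-2-methoxybenzoic acid | COc1c([C@@H](O[Si](C)(C)C(C)(C)C)CC(C)C)ccc(Oc2c(OCC=C)cc(C)cc2C2OCCCO2)c1C(=O)O | intermediate
21 | 3-[(S)-1-(tert-butyldimethylsilyloxy)-3-methylbutyl]-6-[2-(1,3-dioxan-2-yl)-6-hydroxy-4-methylphenoxy]-2-methoxybenzoic acid | COc1c([C@@H](O[Si](C)(C)C(C)(C)C)CC(C)C)ccc(Oc2c(O)cc(C)cc2C2OCCCO2)c1C(=O)O | intermediate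
22 | 6-[2-(1,3-dioxan-2-yl)-6-hydroxy-4-methylphenoxy]-3-[(S)-1-hydroxy-3-methylbutyl]-2-methoxybenzoic acid | COc1c([C@@H](O)CC(C)C)ccc(Oc2c(O)cc(C)cc2C2OCCCO2)c1C(=O)O | intermediate
23 | tenellic acid B, 6-(2-formyl-6-hydroxy-4-methylphenoxy)-3-[(S)-1-hydroxy-3-methylbutyl]-2-methoxybenzoic acid | COc1c([C@@H](O)CC(C)C)ccc(Oc2c(O)cc(C)cc2C=O)c1C(=O)O | target

**Step count and risks**

Total steps: 14. Longest linear sequence: 11 steps (steps 1–8, then 12–14, from compound 1). The ring B branch contributes 3 steps before the coupling.

Steps most likely to fail: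

1. Step 12. The aryl anion may be protonated before CO2 reaches it, by traces of water or by hydrogen transfer from the acetal or allyl C–H of ring B. Alternatively, CO2 may bind the phenoxide as its carbonate so strongly that addition to the aryne is outrun by aryne decomposition. The fallback uses known chemistry, sets out from 11 and 16, and separates the two bond formations. CsF in MeCN at rt (the established aryne O-arylation of phenols, with protonation at C1) should give the C1-unsubstituted diaryl ether F1 with the same regiochemistry. Pd(PPh3)4 and morpholine in THF then remove the allyl group, which would not survive an alkyllithium, to give the phenolic diaryl ether F2. s-BuLi/TMEDA (3 equiv) in THF at −78 → −40 °C first forms the lithium phenoxide and then metalates C1 of ring A, the only position flanked by two ether oxygens (directed ortho-metalation). Quenching with CO2 gives acid 21, where the fallback rejoins the route before step 14.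

2. Step 6. Metalation may be slow at the crowded position between carbamate and methoxy group, because the bulky silyloxyalkyl neighbour pushes the methoxy group toward that site. Metalation at the benzylic carbon next to the silyl ether, followed by silyl migration from oxygen to carbon, may also compete. The fallback sets out from alcohol 6 and silylates the ring before the carbinol is protected. s-BuLi/TMEDA (2.3 equiv) in THF at −78 °C forms the lithium alkoxide, whose carbinol C–H is no longer acidic and which is much smaller than the TBS ether, and then the aryllithium. An excess of TMSCl gives the C,O-bis(trimethylsilyl) compound F3. K2CO3 in MeOH at 0 °C cleaves only the O–Si bond to give the o-silylated carbinol F4. TBSOTf and 2,6-lutidine then give 9, where the fallback rejoins the route.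

3. Step 4. Facial discrimination in the reduction may be poor, because the ortho-methoxy group twists the aryl ketone and the isobutyl group is then not much smaller than the aryl group. The fallback sets the centre by reagent-controlled C–C bond formation and sets out from aldehyde 2. Brown methallylation with (−)-B-(2-methylallyl)diisopinocampheylborane (from (−)-B-methoxydiisopinocampheylborane and 2-methylallylmagnesium chloride) in Et2O at −78 °C, with NaOH/H2O2 work-up, should give the (S)-homoallylic alcohol F5 through a chair transition state. Hydrogenation of the 1,1-disubstituted alkene with H2 and RhCl(PPh3)3 in benzene/EtOH, which leaves the benzylic C–O bond alone, gives 6, where the fallback rejoins the route. It replaces steps 2–4 by two steps.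

**Further compounds**

F1 | step 12 | tert-butyl{(S)-1-[4-(2-allyloxy-6-(1,3-dioxan-2-yl)-4-methylphenoxy)-2-methoxyphenyl]-3-methylbutoxy}dimethylsilane | COc1c([C@@H](O[Si](C)(C)C(C)(C)C)CC(C)C)ccc(Oc2c(OCC=C)cc(C)cc2C2OCCCO2)c1
F2 | step 12 | 2-{4-[(S)-1-(tert-butyldimethylsilyloxy)-3-methylbutyl]-3-methoxyphenoxy}-3-(1,3-dioxan-2-yl)-5-methylphenol | COc1c([C@@H](O[Si](C)(C)C(C)(C)C)CC(C)C)ccc(Oc2c(O)cc(C)cc2C2OCCCO2)c1
F3 | step 6 | 3-methoxy-4-[(S)-3-methyl-1-(trimethylsilyloxy)butyl]-2-(trimethylsilyl)phenyl N,N-diethylcarbamate | CCN(CC)C(=O)Oc1ccc([C@@H](O[Si](C)(C)C)CC(C)C)c(OC)c1[Si](C)(C)C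
F4 | step 6 | 4-[(S)-1-hydroxy-3-methylbutyl]-3-methoxy-2-(trimethylsilyl)phenyl N,N-diethylcarbamate | CCN(CC)C(=O)Oc1ccc([C@@H](O)CC(C)C)c(OC)c1[Si](C)(C)C
F5 | step 4 | 4-[(S)-1-hydroxy-3-methylbut-3-en-1-yl]-3-methoxyphenyl N,N-diethylcarbamate | CCN(CC)C(=O)Oc1ccc([C@@H](O)CC(C)=C)c(OC)c1
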